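Ring A (C1–C5, C10; ent-kaurane numbering) has a gem-dimethyl carbon C4 beside C5 and an unfunctionalised CH2 (C1) beside quaternary C10. This lets C2–C3 be inserted between a C5 isopropenyl group and a C10 formyl group: an iron-hydride HAT radical–polar crossover annulation with acrolein forms C3–C4 (Giese) and C1–C2 (aldol) in one operation, closing ring A on a δ-lactone that already fixes C5 and C10. The lactone is then opened to the C9 vinyl ketone/C7 aldehyde, joined to an iodocyclopentenone (ring D) by a Nozaki–Hiyama–Kishi reaction, and the ten-membered ring is closed by metathesis; hydrogenation and Mannich-base elimination finish the target.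

Key step: step 4

Remark: atoms are numbered as in ent-kaurane (ring A = C1–C5/C10, C9 ketone, C7 acetoxy carbon, ring D = C8/C14/C13/C16/C15, C17 exocyclic CH2); enolates and radicals that live only within one operation are treated as mechanistic intermediates and are not numbered; the 4S outcome of step 1 is assigned to (S)-BINAP by analogy with aryl additions, and the other ligand enantiomer is used if the sense is opposite.

Step 1
Reactants: 1 5,6-dihydro-2H-pyran-2-one; 2 4,4,5,5-tetramethyl-2-(prop-1-en-2-yl)-1,3,2-dioxaborolane (isopropenyl-Bpin)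
Product: 3 (S)-4-(prop-1-en-2-yl)tetrahydro-2H-pyran-2-one
Conditions: [Rh(OH)((S)-BINAP)]2 (cat.), KOH (cat.), dioxane/H2O, 40 °C
Reagents that add atoms: none
Why: Rh-catalysed asymmetric 1,4-addition of an alkenylboron reagent to an unsaturated lactone (Hayashi–Miyaura reaction); the (S)-BINAP–Rh–alkenyl complex should add to one enantioface and set the future C5 (S here, 5R in the target after the priorities change).

Step 2
Reactants: 3 (S)-4-(prop-1-en-2-yl)tetrahydro-2H-pyran-2-one
Product: 4 (3R,4S)-3-methyl-4-(prop-1-en-2-yl)tetrahydro-2H-pyran-2-one (3,4-trans)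
Conditions: LDA, THF, −78 °C; MeI, −78 → −40 °C
Reagents that add atoms: iodomethane (CI)
Why: lithium lactone enolate alkylation, methyl entering anti to the isopropenyl group; this centre is re-enolised in step 3, so its configuration is not critical.

Step 3
Reactants: 4 (3R,4S)-3-methyl-4-(prop-1-en-2-yl)tetrahydro-2H-pyran-2-one
Product: 5 (3S,4R)-3-methyl-2-oxo-4-(prop-1-en-2-yl)tetrahydro-2H-pyran-3-carbaldehyde (CHO trans, CH3 cis to isopropenyl)
Conditions: LDA, THF, −78 °C; HCO2Et, −78 → −20 °C; aqueous work-up
Reagents that add atoms: ethyl formate (CCOC=O)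
Why: crossed-Claisen C-formylation of the tetrasubstituted lithium enolate, the formate approaching anti to the adjacent isopropenyl group, which sets quaternary C10 with CHO (future C1) trans to isopropenyl (future C4); the product is non-enolisable and cannot epimerise.

Step 4
Reactants: 5 (3S,4R)-3-methyl-2-oxo-4-(prop-1-en-2-yl)tetrahydro-2H-pyran-3-carbaldehyde; 6 acrolein
Product: 7 (4aR,8aS)-8-hydroxy-5,5,8a-trimethyl-1-oxooctahydro-1H-isochromene-7-carbaldehyde (trans-fused; the carbinol and formyl-bearing carbons are C1 and C2 of the target, configuration not controlled and not needed)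
Conditions: Fe(acac)3 (20 mol %), PhSiH3 (2 equiv), acrolein (3 equiv), EtOH/(CH2OH)2, 0 °C → rt
Reagents that add atoms: none
Why: An iron hydride formed from Fe(acac)3/PhSiH3 transfers a hydrogen atom to the isopropenyl CH2, the tertiary C4 radical adds to acrolein (C3–C4, Giese addition), the α-formyl radical is reduced by Fe(II) to an iron enolate (radical–polar crossover), and this enolate adds intramolecularly to the formyl group on C10 (C1–C2). The closest known reaction type is the HAT-initiated reductive olefin coupling extended to a Giese/aldol radical–polar crossover annulation between an alkenyl aldehyde and an unsaturated carbonyl compound. Ring A closes by a 6-(enolexo)-exo-trig aldol through a chair in which C1 and C4, trans on the lactone, are both equatorial, so the trans ring fusion (C5–H anti to C10–CH3) is inherited from 5 and no stereocentre of the target is formed or touched. The new centres C1 (carbinol) and C2 (formyl) are governed by that chair transition state but are erased in steps 5–7, so any diastereomer ratio is tolerated. The step needs chemoselective HAT to the only electron-rich 1,1-disubstituted alkene, a polarity-matched intermolecular Giese addition (nucleophilic tertiary radical, excess electron-poor acrolein) and an aldol that outruns enolate protonation, which the proximity of the non-enolisable neopentyl aldehyde should secure.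

Step 5
Reactants: 7 (4aR,8aS)-8-hydroxy-5,5,8a-trimethyl-1-oxooctahydro-1H-isochromene-7-carbaldehyde
Product: 9 (4aR,8aR)-5,5,8a-trimethyl-1-oxo-3,4,4a,5,6,8a-hexahydro-1H-isochromene-7-carbaldehyde, via mesylate 8 (not isolated)
Conditions: MsCl, Et3N, CH2Cl2, 0 °C; then DBU, rt
Reagents that add atoms: none
Why: mesylation and E1cB elimination of the aldol adduct to the conjugated enal (aldol dehydration), which erases C1/C2 stereochemistry so that all diastereomers of 7 converge.

Step 6
Reactants: 9 (4aR,8aR)-5,5,8a-trimethyl-1-oxo-3,4,4a,5,6,8a-hexahydro-1H-isochromene-7-carbaldehyde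
Product: 10 (4aR,8aR)-5,5,8a-trimethyl-3,4,4a,5,6,8a-hexahydro-1H-isochromen-1-one
Conditions: RhCl3·3H2O (cat.), dppp (cat.), diglyme, 160 °C, N2 sweep
Reagents that add atoms: none
Why: Tsuji–Wilkinson decarbonylation of the enal (acyl–Rh–H formation, CO extrusion, C–H reductive elimination) removes the activating formyl carbon; any migration of the ring-A alkene is irrelevant because it is saturated in step 7.

Step 7
Reactants: 10 (4aR,8aR)-5,5,8a-trimethyl-3,4,4a,5,6,8a-hexahydro-1H-isochromen-1-one
Product: 11 (4aR,8aR)-5,5,8a-trimethyloctahydro-1H-isochromen-1-one (trans-fused lactone)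
Conditions: H2 (1 atm), 10% Pd/C, EtOAc, rt
Reagents that add atoms: none
Why: heterogeneous catalytic hydrogenation of the disubstituted ring alkene; no stereocentre is created.

Step 8
Reactants: 11 (4aR,8aR)-5,5,8a-trimethyloctahydro-1H-isochromen-1-one
Product: 12 1-[(1R,2R)-2-(2-hydroxyethyl)-1,3,3-trimethylcyclohexyl]prop-2-en-1-one
Conditions: CH2=CHMgBr (1.2 equiv), THF, −78 → −20 °C; aqueous quench at low temperature
Reagents that add atoms: vinylmagnesium bromide (C=C[Mg]Br)
Why: mono-addition of a Grignard reagent to a lactone, the hindered α-quaternary magnesium hemiketal expected to persist until quench and then open to the C9 vinyl ketone with the free C7 hydroxyl (in equilibrium with its lactol).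

Step 9
Reactants: 12 1-[(1R,2R)-2-(2-hydroxyethyl)-1,3,3-trimethylcyclohexyl]prop-2-en-1-one
Product: 13 2-[(1R,2R)-2,6,6-trimethyl-2-(prop-2-enoyl)cyclohexyl]acetaldehyde
Conditions: Dess–Martin periodinane, NaHCO3, CH2Cl2, 0 °C → rt
Reagents that add atoms: none
Why: Dess–Martin oxidation of the primary alcohol to the C7 aldehyde under buffered, non-basic conditions that avoid enolisation and Michael addition to the vinyl ketone.

Step 10
Reactants: 14 (R)-4-[(tert-butyldimethylsilyl)oxy]cyclopent-2-en-1-one
Product: 15 (2S,3R,4R)-4-[(tert-butyldimethylsilyl)oxy]-2-[(dimethylamino)methyl]-3-vinylcyclopentan-1-one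
Conditions: CH2=CHMgBr, CuBr·SMe2 (cat.), THF, −78 °C; then Me2N=CH2+ I−, −78 → 0 °C
Reagents that add atoms: vinylmagnesium bromide (C=C[Mg]Br); Eschenmoser's salt (C[N+](C)=C.[I-])
Why: copper-catalysed conjugate addition anti to the silyloxy group sets C13, and the regiodefined enolate is trapped in a Mannich reaction trans to the new vinyl group (three-component conjugate addition–enolate trapping); the enolate lies away from the OTBS group, so it does not eliminate.

Step 11
Reactants: 15 (2S,3R,4R)-4-[(tert-butyldimethylsilyl)oxy]-2-[(dimethylamino)methyl]-3-vinylcyclopentan-1-one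
Product: 16 (4S,5S)-5-[(dimethylamino)methyl]-4-vinylcyclopent-2-en-1-one
Conditions: DBU (1.1 equiv), CH2Cl2, 0 °C, short reaction time
Reagents that add atoms: none
Why: E1cB elimination of the β-silyloxy group gives the C8=C14 enone; cold, brief base exposure is chosen to avoid deprotonation at the doubly allylic C13.

Step 12
Reactants: 16 (4S,5S)-5-[(dimethylamino)methyl]-4-vinylcyclopent-2-en-1-one
Product: 17 (4R,5S)-5-[(dimethylamino)methyl]-2-iodo-4-vinylcyclopent-2-en-1-one
Conditions: I2, pyridine, CH2Cl2, 0 °C → rt
Reagents that add atoms: iodine (II)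
Why: α-iodination of the enone by the pyridine addition–iodination–elimination sequence (Baylis–Hillman-type mechanism) places iodine on C8 without touching the stereocentres.

Step 13
Reactants: 13 2-[(1R,2R)-2,6,6-trimethyl-2-(prop-2-enoyl)cyclohexyl]acetaldehyde; 17 (4R,5S)-5-[(dimethylamino)methyl]-2-iodo-4-vinylcyclopent-2-en-1-one
Product: 18 (4S,5S)-5-[(dimethylamino)methyl]-2-[(1R)-1-hydroxy-2-[(1R,2R)-2,6,6-trimethyl-2-(prop-2-enoyl)cyclohexyl]ethyl]-4-vinylcyclopent-2-en-1-one
Conditions: CrCl2 (4 equiv), NiCl2 (cat.), chiral oxazoline–sulfonamide ligand, Et3N, THF, rt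
Reagents that add atoms: none
Why: Nozaki–Hiyama–Kishi addition of the alkenylchromium(III) species to the aldehyde (chemoselective over both ketones) forms C7–C8; the chiral sulfonamide–chromium complex, in the enantiomer that directs attack to the Si face of the aldehyde, should set C7 as R by reagent control.

Step 14
Reactants: 18 (7R)-allylic alcohol from step 13
Product: 19 O-acetyl derivative of 18 (7R acetate)
Conditions: Ac2O, pyridine, CH2Cl2, 0 °C → rt
Reagents that add atoms: acetic anhydride (CC(=O)OC(C)=O)
Why: O-acetylation with a weakly nucleophilic base so that neither the vinyl ketone nor the Morita–Baylis–Hillman-type acetate is attacked.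

Step 15
Reactants: 19 7R acetate with vinyl ketone and C13 vinyl group
Product: 20 (5R,7R,10R,13S,16S)-7-acetoxy-17-(dimethylamino)-16,17-dihydro-8,9-secokaura-8(14),11-diene-9,15-dione (C11=C12 geometry not specified)
Conditions: Hoveyda–Grubbs II (10–15 mol %), camphorsulfonic acid (1.05 equiv), toluene, 1 mM, 80 °C; NaHCO3 work-up
Reagents that add atoms: none
Why: ring-closing metathesis, the catalyst loading on the C13 vinyl group and closing onto the electron-poor vinyl ketone with loss of ethylene to form the ten-membered ring (amine masked as its salt); the alkene geometry is inconsequential.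

Step 16
Reactants: 20 macrocyclic C11=C12 enone
Product: 21 (5R,7R,10R,13S,16S)-7-acetoxy-17-(dimethylamino)-16,17-dihydro-8,9-secokaur-8(14)-ene-9,15-dione
Conditions: H2 (1 atm), RhCl(PPh3)3 (cat.), benzene/EtOH, rt
Reagents that add atoms: none
Why: homogeneous hydrogenation with Wilkinson's catalyst is selective for the disubstituted C11=C12 alkene, and the trisubstituted α-branched C8=C14 enone and the allylic acetate are expected to survive.

Step 17
Reactants: 21 Mannich base macrocycle
Product: 23 (5R,7R,10R,13S)-7-acetoxy-8,9-secokaura-8(14),16-diene-9,15-dione (target), via ammonium iodide 22 (not isolated)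
Conditions: MeI (5 equiv), CH2Cl2/Et2O, rt; then sat. aq. NaHCO3, rt
Reagents that add atoms: none
Why: quaternisation of the Mannich base and E1cB loss of trimethylamine (Mannich-base methylenation end game) unveils the C16=C17 exocyclic enone under conditions mild enough for the allylic acetate; the C16 stereocentre disappears.

Compound list
1 | 5,6-dihydro-2H-pyran-2-one | O=C1C=CCCO1 | starting material
2 | 4,4,5,5-tetramethyl-2-(prop-1-en-2-yl)-1,3,2-dioxaborolane | CC(=C)B1OC(C)(C)C(C)(C)O1 | starting material
3 | (S)-4-(prop-1-en-2-yl)tetrahydro-2H-pyran-2-one | O=C1OCC[C@H](C(C)=C)C1 | intermediate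
4 | (3R,4S)-3-methyl-4-(prop-1-en-2-yl)tetrahydro-2H-pyran-2-one | O=C1OCC[C@H](C(C)=C)[C@H]1C | intermediate
5 | (3S,4R)-3-methyl-2-oxo-4-(prop-1-en-2-yl)tetrahydro-2H-pyran-3-carbaldehyde | O=C1OCC[C@H](C(C)=C)[C@@]1(C)C=O | intermediate
6 | acrolein | C=CC=O | starting material
7 | (4aR,8aS)-8-hydroxy-5,5,8a-trimethyl-1-oxooctahydro-1H-isochromene-7-carbaldehyde (C7/C8 of this name undefined) | O=C3[C@]1(C)C(O)C(C=O)CC(C)(C)[C@H]1CCO3 | intermediate
8 | (4aR,8aS)-7-formyl-5,5,8a-trimethyl-1-oxooctahydro-1H-isochromen-8-yl methanesulfonate | O=C3[C@]1(C)C(OS(C)(=O)=O)C(C=O)CC(C)(C)[C@H]1CCO3 | intermediate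
9 | (4aR,8aR)-5,5,8a-trimethyl-1-oxo-3,4,4a,5,6,8a-hexahydro-1H-isochromene-7-carbaldehyde | O=C3[C@]1(C)C=C(C=O)CC(C)(C)[C@H]1CCO3 | intermediate
10 | (4aR,8aR)-5,5,8a-trimethyl-3,4,4a,5,6,8a-hexahydro-1H-isochromen-1-one | O=C3[C@]1(C)C=CCC(C)(C)[C@H]1CCO3 | intermediate
11 | (4aR,8aR)-5,5,8a-trimethyloctahydro-1H-isochromen-1-one | O=C3[C@]1(C)CCCC(C)(C)[C@H]1CCO3 | intermediate
12 | 1-[(1R,2R)-2-(2-hydroxyethyl)-1,3,3-trimethylcyclohexyl]prop-2-en-1-one | C=CC(=O)[C@]1(C)CCCC(C)(C)[C@H]1CCO | intermediate
13 | 2-[(1R,2R)-2,6,6-trimethyl-2-(prop-2-enoyl)cyclohexyl]acetaldehyde | C=CC(=O)[C@]1(C)CCCC(C)(C)[C@H]1CC=O | intermediate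
14 | (R)-4-[(tert-butyldimethylsilyl)oxy]cyclopent-2-en-1-one | O=C1C=C[C@H](O[Si](C)(C)C(C)(C)C)C1 | starting material
15 | (2S,3R,4R)-4-[(tert-butyldimethylsilyl)oxy]-2-[(dimethylamino)methyl]-3-vinylcyclopentan-1-one | CN(C)C[C@H]1C(=O)C[C@@H](O[Si](C)(C)C(C)(C)C)[C@@H]1C=C | intermediate
16 | (4S,5S)-5-[(dimethylamino)methyl]-4-vinylcyclopent-2-en-1-one | CN(C)C[C@H]1C(=O)C=C[C@@H]1C=C | intermediate
17 | (4R,5S)-5-[(dimethylamino)methyl]-2-iodo-4-vinylcyclopent-2-en-1-one | CN(C)C[C@H]1C(=O)C(I)=C[C@@H]1C=C | intermediate
18 | (4S,5S)-5-[(dimethylamino)methyl]-2-[(1R)-1-hydroxy-2-[(1R,2R)-2,6,6-trimethyl-2-(prop-2-enoyl)cyclohexyl]ethyl]-4-vinylcyclopent-2-en-1-one | C=CC(=O)[C@]1(C)CCCC(C)(C)[C@H]1C[C@@H](O)C2=C[C@H](C=C)[C@@H](CN(C)C)C2=O | intermediate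
19 | O-acetyl derivative of 18 (7R acetate) | C=CC(=O)[C@]1(C)CCCC(C)(C)[C@H]1C[C@@H](OC(C)=O)C2=C[C@H](C=C)[C@@H](CN(C)C)C2=O | intermediate
20 | (5R,7R,10R,13S,16S)-7-acetoxy-17-(dimethylamino)-16,17-dihydro-8,9-secokaura-8(14),11-diene-9,15-dione (C11=C12 geometry not specified) | CN(C)C[C@H]1C(=O)C2=C[C@@H]1C=CC(=O)[C@]1(C)CCCC(C)(C)[C@H]1C[C@H]2OC(C)=O | intermediate
21 | (5R,7R,10R,13S,16S)-7-acetoxy-17-(dimethylamino)-16,17-dihydro-8,9-secokaur-8(14)-ene-9,15-dione | CN(C)C[C@H]1C(=O)C2=C[C@@H]1CCC(=O)[C@]1(C)CCCC(C)(C)[C@H]1C[C@H]2OC(C)=O | intermediate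
22 | N,N,N-trimethylammonium iodide of 21 | C[N+](C)(C)C[C@H]1C(=O)C2=C[C@@H]1CCC(=O)[C@]1(C)CCCC(C)(C)[C@H]1C[C@H]2OC(C)=O.[I-] | intermediate
23 | (5R,7R,10R,13S)-7-acetoxy-8,9-secokaura-8(14),16-diene-9,15-dione | C=C1C(=O)C2=C[C@@H]1CCC(=O)[C@]1(C)CCCC(C)(C)[C@H]1C[C@H]2OC(C)=O | target

Total step count: 17. Longest linear sequence: 14 steps (steps 1–9 and 13–17); the ring-D fragment takes steps 10–12.

Steps most likely to fail

Step 15 (ring-closing metathesis): intermolecular metathesis to dimers and oligomers may outrun closure of the strained ten-membered ring, or the carbene may stall on the enone. Fallback: the two unions are made in the opposite order, so that the ring is closed at C7–C8. Setting out from 13 and 17, cross-metathesis of the vinyl ketone with the C13 vinyl group (Hoveyda–Grubbs II, camphorsulfonic acid, CH2Cl2, 40 °C) should give the (E)-enone iodo-aldehyde F1. An intramolecular Nozaki–Hiyama–Kishi reaction under high dilution (CrCl2, cat. NiCl2, chiral sulfonamide ligand, THF/DMF) should give the macrocyclic 7R alcohol F2. Acetylation (Ac2O, pyridine) comes back to the route at 20, as its E isomer.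

Step 13 (Nozaki–Hiyama–Kishi coupling): the facial selectivity of the addition to the aldehyde may be poor, because the ring-A stereocentres are remote and the ligand may not override the substrate. Fallback: setting out from 13 and 17, the coupling is run without ligand and the C7 epimers are separated. The 7R alcohol 18 continues through step 14. The 7S epimer F3 is converted with inversion by a Mitsunobu esterification with acetic acid (PPh3, DIAD, toluene, 0 °C) and comes back to the route at 19.

Step 4 (radical–polar crossover annulation): protonation of the iron enolate by the alcohol solvent, or retro-aldol of the aldolate, may outrun ring closure onto the hindered neopentyl aldehyde. Fallback: the two bond formations are separated. Setting out from 5, the HAT-initiated reductive olefin coupling with acrolein (Fe(acac)3, PhSiH3, EtOH, 60 °C) is allowed to stop at the Giese adduct, the dialdehyde F4. An amine-catalysed intramolecular aldol condensation (pyrrolidine, AcOH, toluene, 60 °C), in which only the unhindered aldehyde can form the enamine, then closes ring A and comes back to the route at 9.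

Further compounds
F1 | step 15 | (E)-enone iodo-aldehyde from cross-metathesis of 13 and 17 | CN(C)C[C@H]1C(=O)C(I)=C[C@@H]1/C=C/C(=O)[C@]1(C)CCCC(C)(C)[C@H]1CC=O
F2 | step 15 | macrocyclic 7R alcohol with (E)-C11=C12 enone | CN(C)C[C@H]1C(=O)C2=C[C@@H]1/C=C/C(=O)[C@]1(C)CCCC(C)(C)[C@H]1C[C@H]2O
F3 | step 13 | 7S epimer of 18 | C=CC(=O)[C@]1(C)CCCC(C)(C)[C@H]1C[C@H](O)C2=C[C@H](C=C)[C@@H](CN(C)C)C2=O
F4 | step 4 | (3S,4R)-3-methyl-4-(2-methyl-5-oxopentan-2-yl)-2-oxotetrahydro-2H-pyran-3-carbaldehyde | O=C1OCC[C@H](C(C)(C)CCC=O)[C@@]1(C)C=O
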